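**Retrosynthetic overview**
- The target is a 9-hydroxyeremophila-7(11),9-dien-8-one 3-ester. The strategy rests on ring B: the C8 ketone flanked by the C7=C11 isopropylidene group (a pulegone unit) and by the C9-hydroxy C9=C10 enol.
- Cleaving the C3–O ester bond gives the ring A/B alcohol, with its enol masked as a methoxymethyl ether, and (2Z)-3-methyl-4-(angeloyloxy)but-2-enoic acid, made from a propargyl ether by syn-carbocupration and Mitsunobu angeloylation.
- The diosphenol comes from α'-hydroxylation and oxidation of the C8 enone, which comes from oxidation and double-bond shift of an 8-hydroxy-7-isopropenyl trans-decalin.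
- Ring B is closed second, by a C7–C8 carbonyl-ene cyclisation of a ring A aldehyde with trans C10 2-oxoethyl and C5 prenyl arms.
- Ring A is bought as 2-methylcyclohex-2-en-1-one: asymmetric conjugate vinylation with enolate prenylation, then C3 hydroxylation, C4 methylenation and hydroxyl-directed hydrogenation.

Key step: step 9

Assumption: the enantiomer of the chiral ligand in step 1 that gives the (3S) adduct is chosen by a test reaction. Bicyclic compounds carry eremophilane numbering; the C4 and C5 methyl groups define the β face, so the target is 3α-acyloxy and the trans-decalins are 10α-H.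

**Route**

Step 1
Reactants: 1 2-methylcyclohex-2-en-1-one; 2 vinylmagnesium bromide; 3 1-bromo-3-methylbut-2-ene
Product: 5 (2S,3S)-3-ethenyl-2-methyl-2-(3-methylbut-2-en-1-yl)cyclohexan-1-one, via magnesium enolate 4 (not isolated)
Conditions: Cu(OTf)2 (5 mol%), chiral 4,5-diphenylimidazolinium salt as N-heterocyclic carbene precursor (6 mol%), Et2O, −30 °C, slow addition of 2; then 3, DMPU, −30 °C to rt
Reagents that add atoms: none
Why: Copper-catalysed asymmetric conjugate addition of a Grignard reagent to an α-substituted cyclic enone with trapping of the magnesium enolate; the chiral copper complex sets C3 (later C10), and prenyl bromide attacks the tetrasubstituted enolate anti to the neighbouring vinyl group, which sets the quaternary C2 (later C5) trans to it.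

Step 2
Reactants: 5 (2S,3S)-3-ethenyl-2-methyl-2-(3-methylbut-2-en-1-yl)cyclohexan-1-one
Product: 7 (2S,3S)-3-(2-hydroxyethyl)-2-methyl-2-(3-methylbut-2-en-1-yl)cyclohexan-1-one, via B-alkyl-9-BBN adduct 6 (not isolated)
Conditions: 9-BBN, THF, 0 °C to rt; then H2O2, aq NaOH, 0 °C
Reagents that add atoms: hydrogen peroxide, OO
Why: Hydroboration–oxidation, in which 9-BBN adds anti-Markovnikov to the monosubstituted alkene much faster than it attacks the trisubstituted prenyl alkene or reduces the hindered α-quaternary ketone; no stereocentre is formed.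

Step 3
Reactants: 7 (2S,3S)-3-(2-hydroxyethyl)-2-methyl-2-(3-methylbut-2-en-1-yl)cyclohexan-1-one
Product: 8 (2S,3S)-2-methyl-2-(3-methylbut-2-en-1-yl)-3-[2-(triethylsilyloxy)ethyl]cyclohexan-1-one
Conditions: Et3SiCl, imidazole, CH2Cl2, 0 °C
Reagents that add atoms: chlorotriethylsilane, CC[Si](Cl)(CC)CC
Why: Silylation of the primary alcohol, chosen because a primary triethylsilyl ether can later be oxidised directly to the aldehyde in the presence of a secondary TBS ether.

Step 4
Reactants: 8 (2S,3S)-2-methyl-2-(3-methylbut-2-en-1-yl)-3-[2-(triethylsilyloxy)ethyl]cyclohexan-1-one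
Product: 10 (2S,3S,6R)-6-hydroxy-2-methyl-2-(3-methylbut-2-en-1-yl)-3-[2-(triethylsilyloxy)ethyl]cyclohexan-1-one, via potassium enolate 9 (not isolated)
Conditions: KN(SiMe3)2, THF, −78 °C; 2-(phenylsulfonyl)-3-phenyloxaziridine, −78 °C; AcOH quench
Reagents that add atoms: 2-(phenylsulfonyl)-3-phenyloxaziridine, O=S(=O)(c1ccccc1)N1OC1c1ccccc1
Why: Enolate oxidation with an N-sulfonyloxaziridine, regiospecific because C2 is quaternary; the oxidant should approach C6 anti to the pseudoaxial C2 methyl group and give the equatorial (6R) alcohol, which is also the more stable epimer.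

Step 5
Reactants: 10 (2S,3S,6R)-6-hydroxy-2-methyl-2-(3-methylbut-2-en-1-yl)-3-[2-(triethylsilyloxy)ethyl]cyclohexan-1-one
Product: 11 (1R,3S,4S)-3-methyl-3-(3-methylbut-2-en-1-yl)-2-methylidene-4-[2-(triethylsilyloxy)ethyl]cyclohexan-1-ol
Conditions: Ph3PCH3Br (4 equiv), KOtBu (3.8 equiv), toluene, 0 to 80 °C
Reagents that add atoms: methyltriphenylphosphonium bromide, C[P+](c1ccccc1)(c1ccccc1)c1ccccc1.[Br-]
Why: Wittig methylenation with excess ylide at elevated temperature, workable on this hindered ketone because the α-alkoxide blocks enolisation toward the carbinol carbon and the other α-carbon is quaternary, so no stereocentre is at risk.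

Step 6
Reactants: 11 (1R,3S,4S)-3-methyl-3-(3-methylbut-2-en-1-yl)-2-methylidene-4-[2-(triethylsilyloxy)ethyl]cyclohexan-1-ol
Product: 12 (1R,2R,3S,4S)-2,3-dimethyl-3-(3-methylbut-2-en-1-yl)-4-[2-(triethylsilyloxy)ethyl]cyclohexan-1-ol
Conditions: H2 (40 bar), [Rh(nbd)(dppb)]BF4 (5–10 mol%; nbd = norbornadiene, dppb = 1,4-bis(diphenylphosphino)butane), CH2Cl2, rt
Reagents that add atoms: none
Why: Hydroxyl-directed homogeneous hydrogenation, in which the cationic rhodium catalyst binds the allylic hydroxyl and delivers hydrogen to C2 from the OH face (also the face away from the axial C3 methyl), so the new methyl group ends trans to OH and cis to the C3 methyl, while this catalyst reduces the undirected trisubstituted prenyl alkene only slowly.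

Step 7
Reactants: 12 (1R,2R,3S,4S)-2,3-dimethyl-3-(3-methylbut-2-en-1-yl)-4-[2-(triethylsilyloxy)ethyl]cyclohexan-1-ol
Product: 13 tert-butyl({(1R,2R,3S,4S)-2,3-dimethyl-3-(3-methylbut-2-en-1-yl)-4-[2-(triethylsilyloxy)ethyl]cyclohexyl}oxy)dimethylsilane
Conditions: TBSOTf, 2,6-lutidine, CH2Cl2, −78 to 0 °C
Reagents that add atoms: tert-butyldimethylsilyl trifluoromethanesulfonate, CC(C)(C)[Si](C)(C)OS(=O)(=O)C(F)(F)F
Why: Silylation of the hindered secondary alcohol with the silyl triflate, which leaves the primary triethylsilyl ether and the alkene untouched.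

Step 8
Reactants: 13 tert-butyl({(1R,2R,3S,4S)-2,3-dimethyl-3-(3-methylbut-2-en-1-yl)-4-[2-(triethylsilyloxy)ethyl]cyclohexyl}oxy)dimethylsilane
Product: 15 2-[(1S,2S,3R,4R)-4-(tert-butyldimethylsilyloxy)-2,3-dimethyl-2-(3-methylbut-2-en-1-yl)cyclohexyl]acetaldehyde, via primary alcohol 14 (not isolated)
Conditions: (COCl)2 (4 equiv), DMSO (8 equiv), CH2Cl2, −78 to −40 °C; Et3N, −78 to 0 °C
Reagents that add atoms: none
Why: Swern oxidation applied directly to a primary triethylsilyl ether, which is cleaved by the chlorosulfonium/HCl medium and oxidised in the same flask while the hindered secondary TBS ether stays intact; no stereocentre is touched.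

Step 9
Reactants: 15 2-[(1S,2S,3R,4R)-4-(tert-butyldimethylsilyloxy)-2,3-dimethyl-2-(3-methylbut-2-en-1-yl)cyclohexyl]acetaldehyde
Product: 16 3α-(tert-butyldimethylsilyloxy)-7α-isopropenyl-eremophil-11(12)-en-8β-ol (trans-decalin; 10α-H; 4β,5β-dimethyl)
Conditions: Me2AlCl (1.5 equiv), CH2Cl2, −78 °C; cold 1 M HCl quench
Reagents that add atoms: none
Why: Me2AlCl binds the C8 aldehyde oxygen, C7 of the prenyl alkene bonds to C8 and an allylic hydrogen of a C11 methyl group passes to oxygen through a six-membered chair-like array, a concerted type 1 intramolecular carbonyl-ene reaction of a 6-enal, the reaction class that converts citronellal into isopulegol. Ring B (C5–C6–C7–C8–C9–C10) closes in the 6-exo mode with respect to the alkene, so C7=C11 ends outside the ring as the isopropenyl group, and the ring fusion is trans because the two arms sit trans-diequatorial on the ring A chair (C5 methyl axial, C4 methyl and C3 silyloxy equatorial). C8 is set by the Lewis-acid-bound oxygen taking the equatorial place in the forming chair (8β-OH) and C7 by the alkene terminus also lying equatorial (7α-isopropenyl); both centres are removed in steps 10 to 12, so their ratio is not critical. The selectivity that is needed is ene over stepwise Prins chemistry (chloride capture at C11, proton loss into the ring, aldol reactions); it is secured by the 1,6-relationship and preorganisation of the arms, by −78 °C, and by Me2AlCl, whose methyl groups consume any released proton so that no protic acid builds up. The secondary TBS ether does not react under these conditions.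

Step 10
Reactants: 16 3α-(tert-butyldimethylsilyloxy)-7α-isopropenyl-eremophil-11(12)-en-8β-ol
Product: 18 3α-(tert-butyldimethylsilyloxy)eremophil-7(11)-en-8-one (10α-H), via isopropenyl ketone 17 (not isolated)
Conditions: (COCl)2, DMSO, CH2Cl2, −78 °C; Et3N; then DBU, 0 °C to rt
Reagents that add atoms: none
Why: Swern oxidation followed by base-mediated conjugation, in which the C8 carbinol becomes the ketone and DBU moves the 11(12) double bond through the dienolate into the more stable tetrasubstituted 7(11) position, which removes the C7 and C8 stereocentres.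

Step 11
Reactants: 18 3α-(tert-butyldimethylsilyloxy)eremophil-7(11)-en-8-one
Product: 20 9α-hydroxy-3α-(tert-butyldimethylsilyloxy)eremophil-7(11)-en-8-one, via potassium dienolate 19 (not isolated)
Conditions: KN(SiMe3)2, THF, −78 °C; 2-(phenylsulfonyl)-3-phenyloxaziridine, −78 °C; AcOH quench
Reagents that add atoms: 2-(phenylsulfonyl)-3-phenyloxaziridine, O=S(=O)(c1ccccc1)N1OC1c1ccccc1
Why: Kinetic α'-enolate formation and oxaziridine hydroxylation, in which the amide base at −78 °C removes a C9 proton in preference to a γ proton and the oxidant should attack anti to the axial C5 methyl group; the C9 configuration is lost in step 12 and is immaterial.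

Step 12
Reactants: 20 9α-hydroxy-3α-(tert-butyldimethylsilyloxy)eremophil-7(11)-en-8-one
Product: 22 9-hydroxy-3α-(tert-butyldimethylsilyloxy)eremophila-7(11),9-dien-8-one, via 8,9-dione 21 (not isolated)
Conditions: Dess–Martin periodinane, CH2Cl2, 0 °C to rt
Reagents that add atoms: none
Why: Dess–Martin oxidation of the acyloin to the 8,9-dione, which enolises toward C10 to the conjugated diosphenol and so removes the C9 and C10 stereocentres as the target requires.

Step 13
Reactants: 22 9-hydroxy-3α-(tert-butyldimethylsilyloxy)eremophila-7(11),9-dien-8-one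
Product: 23 9-(methoxymethoxy)-3α-(tert-butyldimethylsilyloxy)eremophila-7(11),9-dien-8-one
Conditions: MOMCl, iPr2NEt, Bu4NI (cat.), CH2Cl2, 0 to 40 °C
Reagents that add atoms: chloromethyl methyl ether, COCCl
Why: O-Alkylation of the acidic enol (Williamson-type acetal formation), which masks the diosphenol hydroxyl so that it cannot compete with the C3 hydroxyl in the later acylation.

Step 14
Reactants: 23 9-(methoxymethoxy)-3α-(tert-butyldimethylsilyloxy)eremophila-7(11),9-dien-8-one
Product: 24 3α-hydroxy-9-(methoxymethoxy)eremophila-7(11),9-dien-8-one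
Conditions: HF·pyridine, pyridine, THF, 0 °C to rt
Reagents that add atoms: none
Why: Fluoride-mediated desilylation, which cleaves the secondary TBS ether and leaves the methoxymethyl enol ether and the cross-conjugated dienone intact.

Step 15
Reactants: 25 tert-butyldimethyl(prop-2-yn-1-yloxy)silane
Product: 27 tert-butyl 4-(tert-butyldimethylsilyloxy)but-2-ynoate, via lithium acetylide 26 (not isolated)
Conditions: n-BuLi, THF, −78 °C; Boc2O, −78 to 0 °C; AcOH quench
Reagents that add atoms: di-tert-butyl dicarbonate, CC(C)(C)OC(=O)OC(=O)OC(C)(C)C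
Why: Acylation of a lithium acetylide with the dicarbonate, a standard route to tert-butyl ynoates.

Step 16
Reactants: 27 tert-butyl 4-(tert-butyldimethylsilyloxy)but-2-ynoate
Product: 29 tert-butyl (2Z)-4-(tert-butyldimethylsilyloxy)-3-methylbut-2-enoate, via alkenylcuprate 28 (not isolated)
Conditions: Me2CuLi (from MeLi and CuI), THF, −78 °C; AcOH quench at −78 °C
Reagents that add atoms: lithium dimethylcuprate, [Li+].C[Cu-]C
Why: Syn-carbocupration (conjugate addition of a lithium dialkylcuprate to an ynoate), in which methyl and copper add to the same side of the alkyne and protonation of the alkenylcopper at −78 °C with retention fixes the 2Z geometry (CH2O cis to the ester).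

Step 17
Reactants: 29 tert-butyl (2Z)-4-(tert-butyldimethylsilyloxy)-3-methylbut-2-enoate
Product: 30 tert-butyl (2Z)-4-hydroxy-3-methylbut-2-enoate
Conditions: HF·pyridine, pyridine, THF, 0 °C; used at once
Reagents that add atoms: none
Why: Buffered fluoride desilylation frees the allylic alcohol, and the bulky tert-butyl ester should slow lactonisation to the butenolide long enough for immediate use.

Step 18
Reactants: 30 tert-butyl (2Z)-4-hydroxy-3-methylbut-2-enoate; 31 angelic acid [(2Z)-2-methylbut-2-enoic acid]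
Product: 32 tert-butyl (2Z)-3-methyl-4-{[(2Z)-2-methylbut-2-enoyl]oxy}but-2-enoate
Conditions: PPh3, DIAD, THF, 0 °C
Reagents that add atoms: none
Why: Mitsunobu esterification, in which the alcohol is activated and displaced by angelate at the primary allylic carbon (SN2), so the angeloyl carbonyl is never activated and its 2Z geometry is kept.

Step 19
Reactants: 32 tert-butyl (2Z)-3-methyl-4-{[(2Z)-2-methylbut-2-enoyl]oxy}but-2-enoate
Product: 33 (2Z)-3-methyl-4-{[(2Z)-2-methylbut-2-enoyl]oxy}but-2-enoic acid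
Conditions: TFA, CH2Cl2, 0 °C to rt
Reagents that add atoms: none
Why: Acidolysis of the tert-butyl ester (loss of 2-methylpropene) frees the acid while the allylic angelate and both alkene geometries persist.

Step 20
Reactants: 24 3α-hydroxy-9-(methoxymethoxy)eremophila-7(11),9-dien-8-one; 33 (2Z)-3-methyl-4-{[(2Z)-2-methylbut-2-enoyl]oxy}but-2-enoic acid
Product: 34 9-(methoxymethoxy)-8-oxoeremophila-7(11),9-dien-3α-yl (2Z)-3-methyl-4-{[(2Z)-2-methylbut-2-enoyl]oxy}but-2-enoate
Conditions: DCC, DMAP (0.2 equiv), CH2Cl2, 0 °C to rt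
Reagents that add atoms: none
Why: Steglich esterification of the equatorial C3 hydroxyl with retention at C3, run without added amine base to limit vinylketene formation and Z/E isomerisation of the β,β-disubstituted enoic acid.

Step 21
Reactants: 34 9-(methoxymethoxy)-8-oxoeremophila-7(11),9-dien-3α-yl (2Z)-3-methyl-4-{[(2Z)-2-methylbut-2-enoyl]oxy}but-2-enoate
Product: 35 (1R,2R,8aR)-5-hydroxy-1,8a-dimethyl-6-oxo-7-(propan-2-ylidene)-1,2,3,4,6,7,8,8a-octahydronaphthalen-2-yl (2Z)-3-methyl-4-{[(2Z)-2-methylbut-2-enoyl]oxy}but-2-enoate (CNP0228871.1)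
Conditions: TFA/CH2Cl2/H2O (10:88:2), 0 °C
Reagents that add atoms: none
Why: Acid-catalysed cleavage of the methoxymethyl enol ether (acetal hydrolysis with the diosphenol as leaving group) releases the free enol, and the ester groups should survive brief cold acid.

**Compound list**
1 | 2-methylcyclohex-2-en-1-one | CC1=CCCCC1=O | starting material
2 | vinylmagnesium bromide | C=C[Mg]Br | starting material
3 | 1-bromo-3-methylbut-2-ene (prenyl bromide) | CC(C)=CCBr | starting material
4 | bromomagnesium (3S)-3-ethenyl-2-methylcyclohex-1-en-1-olate | C=C[C@@H]1CCCC(O[Mg]Br)=C1C | intermediate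
5 | (2S,3S)-3-ethenyl-2-methyl-2-(3-methylbut-2-en-1-yl)cyclohexan-1-one (vinyl and prenyl trans) | C=C[C@@H]1CCCC(=O)[C@@]1(C)CC=C(C)C | intermediate
6 | B-alkyl-9-borabicyclo[3.3.1]nonane adduct of 5 (boron on the terminal carbon of the former vinyl group; ring centres as in 5) | B1(C2CCCC1CCC2)CC[C@@H]3CCCC(=O)[C@@]3(C)CC=C(C)C | intermediate
7 | (2S,3S)-3-(2-hydroxyethyl)-2-methyl-2-(3-methylbut-2-en-1-yl)cyclohexan-1-one | OCC[C@@H]1CCCC(=O)[C@@]1(C)CC=C(C)C | intermediate
8 | (2S,3S)-2-methyl-2-(3-methylbut-2-en-1-yl)-3-[2-(triethylsilyloxy)ethyl]cyclohexan-1-one | CC[Si](CC)(CC)OCC[C@@H]1CCCC(=O)[C@@]1(C)CC=C(C)C | intermediate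
9 | potassium enolate of 8 (C1=C6 enolate) | [K+].CC[Si](CC)(CC)OCC[C@@H]1CCC=C([O-])[C@@]1(C)CC=C(C)C | intermediate
10 | (2S,3S,6R)-6-hydroxy-2-methyl-2-(3-methylbut-2-en-1-yl)-3-[2-(triethylsilyloxy)ethyl]cyclohexan-1-one | CC[Si](CC)(CC)OCC[C@@H]1CC[C@@H](O)C(=O)[C@@]1(C)CC=C(C)C | intermediate
11 | (1R,3S,4S)-3-methyl-3-(3-methylbut-2-en-1-yl)-2-methylidene-4-[2-(triethylsilyloxy)ethyl]cyclohexan-1-ol | CC[Si](CC)(CC)OCC[C@@H]1CC[C@@H](O)C(=C)[C@@]1(C)CC=C(C)C | intermediate
12 | (1R,2R,3S,4S)-2,3-dimethyl-3-(3-methylbut-2-en-1-yl)-4-[2-(triethylsilyloxy)ethyl]cyclohexan-1-ol | CC[Si](CC)(CC)OCC[C@@H]1CC[C@@H](O)[C@H](C)[C@@]1(C)CC=C(C)C | intermediate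
13 | tert-butyl({(1R,2R,3S,4S)-2,3-dimethyl-3-(3-methylbut-2-en-1-yl)-4-[2-(triethylsilyloxy)ethyl]cyclohexyl}oxy)dimethylsilane | CC[Si](CC)(CC)OCC[C@@H]1CC[C@@H](O[Si](C)(C)C(C)(C)C)[C@H](C)[C@@]1(C)CC=C(C)C | intermediate
14 | 2-[(1S,2S,3R,4R)-4-(tert-butyldimethylsilyloxy)-2,3-dimethyl-2-(3-methylbut-2-en-1-yl)cyclohexyl]ethan-1-ol | OCC[C@@H]1CC[C@@H](O[Si](C)(C)C(C)(C)C)[C@H](C)[C@@]1(C)CC=C(C)C | intermediate
15 | 2-[(1S,2S,3R,4R)-4-(tert-butyldimethylsilyloxy)-2,3-dimethyl-2-(3-methylbut-2-en-1-yl)cyclohexyl]acetaldehyde (ene precursor) | O=CC[C@@H]1CC[C@@H](O[Si](C)(C)C(C)(C)C)[C@H](C)[C@@]1(C)CC=C(C)C | intermediate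
16 | 3α-(tert-butyldimethylsilyloxy)-7α-isopropenyl-eremophil-11(12)-en-8β-ol (trans-decalin; 10α-H; ene product) | CC(C)(C)[Si](C)(C)O[C@@H]1CC[C@H]2C[C@@H](O)[C@H](C(C)=C)C[C@]2(C)[C@H]1C | intermediate
17 | 3α-(tert-butyldimethylsilyloxy)-7α-isopropenyl-eremophil-11(12)-en-8-one | CC(C)(C)[Si](C)(C)O[C@@H]1CC[C@H]2CC(=O)[C@H](C(C)=C)C[C@]2(C)[C@H]1C | intermediate
18 | 3α-(tert-butyldimethylsilyloxy)eremophil-7(11)-en-8-one (10α-H) | CC(C)(C)[Si](C)(C)O[C@@H]1CC[C@H]2CC(=O)C(=C(C)C)C[C@]2(C)[C@H]1C | intermediate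
19 | potassium 8(9)-dienolate of 18 | [K+].CC(C)(C)[Si](C)(C)O[C@@H]1CC[C@H]2C=C([O-])C(=C(C)C)C[C@]2(C)[C@H]1C | intermediate
20 | 9α-hydroxy-3α-(tert-butyldimethylsilyloxy)eremophil-7(11)-en-8-one (expected major C9 epimer) | CC(C)(C)[Si](C)(C)O[C@@H]1CC[C@H]2[C@H](O)C(=O)C(=C(C)C)C[C@]2(C)[C@H]1C | intermediate
21 | 3α-(tert-butyldimethylsilyloxy)eremophil-7(11)-ene-8,9-dione | CC(C)(C)[Si](C)(C)O[C@@H]1CC[C@H]2C(=O)C(=O)C(=C(C)C)C[C@]2(C)[C@H]1C | intermediate
22 | 9-hydroxy-3α-(tert-butyldimethylsilyloxy)eremophila-7(11),9-dien-8-one | CC(C)(C)[Si](C)(C)O[C@@H]1CCC2=C(O)C(=O)C(=C(C)C)C[C@]2(C)[C@H]1C | intermediate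
23 | 9-(methoxymethoxy)-3α-(tert-butyldimethylsilyloxy)eremophila-7(11),9-dien-8-one | CC(C)(C)[Si](C)(C)O[C@@H]1CCC2=C(OCOC)C(=O)C(=C(C)C)C[C@]2(C)[C@H]1C | intermediate
24 | 3α-hydroxy-9-(methoxymethoxy)eremophila-7(11),9-dien-8-one | O[C@@H]1CCC2=C(OCOC)C(=O)C(=C(C)C)C[C@]2(C)[C@H]1C | intermediate
25 | tert-butyldimethyl(prop-2-yn-1-yloxy)silane | C#CCO[Si](C)(C)C(C)(C)C | starting material
26 | lithium acetylide of 25 | [Li]C#CCO[Si](C)(C)C(C)(C)C | intermediate
27 | tert-butyl 4-(tert-butyldimethylsilyloxy)but-2-ynoate | CC(C)(C)OC(=O)C#CCO[Si](C)(C)C(C)(C)C | intermediate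
28 | lithium methyl(alkenyl)cuprate from syn-addition to 27 (Cu on C2, cis to the new C3 methyl) | [Li+].CC(C)(C)[Si](C)(C)OC/C(C)=C(/[Cu-]C)C(=O)OC(C)(C)C | intermediate
29 | tert-butyl (2Z)-4-(tert-butyldimethylsilyloxy)-3-methylbut-2-enoate | CC(C)(C)[Si](C)(C)OC/C(C)=C\C(=O)OC(C)(C)C | intermediate
30 | tert-butyl (2Z)-4-hydroxy-3-methylbut-2-enoate | OC/C(C)=C\C(=O)OC(C)(C)C | intermediate
31 | angelic acid, (2Z)-2-methylbut-2-enoic acid | C/C=C(/C)C(=O)O | starting material
32 | tert-butyl (2Z)-3-methyl-4-{[(2Z)-2-methylbut-2-enoyl]oxy}but-2-enoate | C/C=C(/C)C(=O)OC/C(C)=C\C(=O)OC(C)(C)C | intermediate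
33 | (2Z)-3-methyl-4-{[(2Z)-2-methylbut-2-enoyl]oxy}but-2-enoic acid | C/C=C(/C)C(=O)OC/C(C)=C\C(=O)O | intermediate
34 | 9-(methoxymethoxy)-8-oxoeremophila-7(11),9-dien-3α-yl (2Z)-3-methyl-4-{[(2Z)-2-methylbut-2-enoyl]oxy}but-2-enoate | C/C=C(/C)C(=O)OC/C(C)=C\C(=O)O[C@@H]1CCC2=C(OCOC)C(=O)C(=C(C)C)C[C@]2(C)[C@H]1C | intermediate
35 | (1R,2R,8aR)-5-hydroxy-1,8a-dimethyl-6-oxo-7-(propan-2-ylidene)-1,2,3,4,6,7,8,8a-octahydronaphthalen-2-yl (2Z)-3-methyl-4-{[(2Z)-2-methylbut-2-enoyl]oxy}but-2-enoate | C/C=C(/C)C(=O)OC/C(C)=C\C(=O)O[C@@H]1CCC2=C(O)C(=O)C(=C(C)C)C[C@]2(C)[C@H]1C | target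

**Step count**
Total: 21 steps. Longest linear sequence: 16 steps (steps 1–14, 20 and 21, from 2-methylcyclohex-2-en-1-one); the side-chain acid takes 5 steps (15–19).

**Steps most likely to fail**

Step 1. The copper-catalysed addition of an sp2 Grignard reagent to the α-substituted enone may run with low enantioselectivity or with competing 1,2-addition, and C-alkylation of the magnesium enolate may be slow. The fallback sets out from 1 (with 2 and 3). The same tandem addition–prenylation is run with achiral CuBr·SMe2 catalysis, which is expected to give the racemic trans-ketone: 5 together with its enantiomer (2R,3R)-3-ethenyl-2-methyl-2-(3-methylbut-2-en-1-yl)cyclohexan-1-one F1. The two are separated by preparative chromatography on a chiral stationary phase, and the route is rejoined at 5.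

Step 9. The Lewis-acid-bound aldehyde may react stepwise through a C11 cation (chloride capture, proton loss to other alkene isomers) or by aldol oligomerisation instead of the concerted ene path. The fallback sets out from 15 and forms the same C7–C8 bond by alkene acylation. Pinnick oxidation (NaClO2, NaH2PO4, 2-methylbut-2-ene, tBuOH/H2O) gives [(1S,2S,3R,4R)-4-(tert-butyldimethylsilyloxy)-2,3-dimethyl-2-(3-methylbut-2-en-1-yl)cyclohexyl]acetic acid F2. Oxalyl chloride with catalytic DMF gives the acid chloride F3. SnCl4 in CH2Cl2 at −78 °C should close ring B by intramolecular acylation of the prenyl alkene (the cyclisation known for citronellic acid chloride) to give 11-chloro-3α-(tert-butyldimethylsilyloxy)eremophilan-8-one F4. DBU then eliminates HCl, and the route is rejoined at 18.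

Step 6. The catalyst may also reduce the prenyl alkene, isomerise the allylic alcohol to the ketone, or add hydrogen with poor facial selectivity at the hindered methylidene group. The fallback sets out from 11 and avoids hydrogen gas. Dess–Martin oxidation gives the α-methylene ketone (3S,4S)-3-methyl-3-(3-methylbut-2-en-1-yl)-2-methylidene-4-[2-(triethylsilyloxy)ethyl]cyclohexan-1-one F5. Conjugate reduction with [(Ph3P)CuH]6, which does not touch isolated alkenes, followed by protonation and NaOMe equilibration, should give the equatorial 2-methyl ketone (2R,3S,4S)-2,3-dimethyl-3-(3-methylbut-2-en-1-yl)-4-[2-(triethylsilyloxy)ethyl]cyclohexan-1-one F6. Dissolving-metal reduction (Li, liquid NH3, THF, tBuOH) should give the equatorial alcohol, and the route is rejoined at 12.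

Further compounds
F1 | step 1 | (2R,3R)-3-ethenyl-2-methyl-2-(3-methylbut-2-en-1-yl)cyclohexan-1-one | C=C[C@H]1CCCC(=O)[C@]1(C)CC=C(C)C
F2 | step 9 | [(1S,2S,3R,4R)-4-(tert-butyldimethylsilyloxy)-2,3-dimethyl-2-(3-methylbut-2-en-1-yl)cyclohexyl]acetic acid | OC(=O)C[C@@H]1CC[C@@H](O[Si](C)(C)C(C)(C)C)[C@H](C)[C@@]1(C)CC=C(C)C
F3 | step 9 | [(1S,2S,3R,4R)-4-(tert-butyldimethylsilyloxy)-2,3-dimethyl-2-(3-methylbut-2-en-1-yl)cyclohexyl]acetyl chloride | O=C(Cl)C[C@@H]1CC[C@@H](O[Si](C)(C)C(C)(C)C)[C@H](C)[C@@]1(C)CC=C(C)C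
F4 | step 9 | 11-chloro-3α-(tert-butyldimethylsilyloxy)eremophilan-8-one (10α-H; C7 epimers) | CC(C)(C)[Si](C)(C)O[C@@H]1CC[C@H]2CC(=O)C(C(C)(C)Cl)C[C@]2(C)[C@H]1C
F5 | step 6 | (3S,4S)-3-methyl-3-(3-methylbut-2-en-1-yl)-2-methylidene-4-[2-(triethylsilyloxy)ethyl]cyclohexan-1-one | CC[Si](CC)(CC)OCC[C@@H]1CCC(=O)C(=C)[C@@]1(C)CC=C(C)C
F6 | step 6 | (2R,3S,4S)-2,3-dimethyl-3-(3-methylbut-2-en-1-yl)-4-[2-(triethylsilyloxy)ethyl]cyclohexan-1-one | CC[Si](CC)(CC)OCC[C@@H]1CCC(=O)[C@H](C)[C@@]1(C)CC=C(C)C
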